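The β-hydroxy ketone is cut by an aldol disconnection into 2,2-dimethylchroman-6-carbaldehyde and the dihydrobenzofuranyl methyl ketone. The pyran ring of the chroman (O1, C2, C3, C4, C4a, C8a) is not closed onto an arene: its O1–C2–C3–C4 chain is first tied to one carbon as the spiro-oxolane of a cyclohexadienone made by dearomatising a para-substituted phenol. A Lewis-acid dienone–phenol rearrangement then moves C4 to the neighbouring ring carbon, so that the five-membered ring becomes the six-membered one, the arene returns, and the dienone oxygen is left on C6, para to O1, exactly where the side chain sits; triflation in the same flask makes it the handle for the formyl carbon.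

Key step: step 3

Assumption: the sense of induction of the two chiral catalysts (steps 5 and 8) is taken from their behaviour with the parent substrates; in each case the antipode meant is the one that delivers the (S)-centre.

Step 1
Reactants: 1 4-(4-hydroxyphenyl)butan-2-one
Product: 2 4-(3-hydroxy-3-methylbutyl)phenol
Conditions: MeMgBr (3 equiv), THF, 0 °C to rt; aq. NH4Cl
Reagents that add atoms: methylmagnesium bromide, C[Mg]Br
Why: Grignard addition to a methyl ketone; the first equivalent only deprotonates the phenol and the phenoxide is inert, so the excess reagent should add cleanly to the carbonyl to give the tertiary alcohol.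

Step 2
Reactants: 2 4-(3-hydroxy-3-methylbutyl)phenol
Product: 3 2,2-dimethyl-1-oxaspiro[4.5]deca-6,9-dien-8-one
Conditions: PhI(OAc)2 (1.1 equiv), (CF3)2CHOH, 0 °C
Reagents that add atoms: none
Why: Oxidative dearomatisation of a para-alkylphenol by trivalent iodine; ligand exchange at iodine and loss of iodobenzene make the para carbon electrophilic, and the tethered tertiary hydroxyl should capture it in a 5-exo spiroetherification that is helped by the gem-dimethyl group and not intercepted by the non-nucleophilic solvent.

Step 3
Reactants: 3 2,2-dimethyl-1-oxaspiro[4.5]deca-6,9-dien-8-one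
Product: 5 2,2-dimethylchroman-6-yl trifluoromethanesulfonate, via 2,2-dimethylchroman-6-ol 4 (not isolated)
Conditions: BF3·OEt2 (1.2 equiv), CH2Cl2, −40 to 0 °C; then pyridine, Tf2O, 0 °C
Reagents that add atoms: trifluoromethanesulfonic anhydride, O=S(=O)(OS(=O)(=O)C(F)(F)F)C(F)(F)F
Why: BF3 binds the dienone oxygen and generates a hydroxypentadienyl cation with positive charge on the two ring carbons flanking the spiro centre. A suprafacial 1,2-shift of the oxolane CH2 (the later C4) from the spiro carbon to one of these carbons gives an oxocarbenium ion at the former spiro carbon, and loss of a proton aromatises to chromanol 4; this is a dienone–phenol rearrangement, the closest known type being the acid-catalysed rearrangement of 4-alkyl-4-alkoxycyclohexadienones (p-quinol ethers) to alkylhydroquinone ethers. The six-membered ring is therefore not closed by a cyclisation but arises by one-carbon ring expansion of the five-membered spiro ether (bond C4–C8a broken, bond C4–C4a made), and no stereocentre is formed. The selectivity needed is migration of carbon and not of oxygen, which the ring oxygen itself secures because only carbon migration leaves the charge on the oxygen-bearing carbon, while the mirror plane of the dienone makes both flanking carbons equivalent so that a single regioisomer can form. Ionisation of the tertiary C–O bonds is the competing path and is held back by low temperature and by the Lewis acid sitting on the more basic carbonyl oxygen. Pyridine then frees the phenol and Tf2O sulfonylates it in the same flask.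

Step 4
Reactants: 5 2,2-dimethylchroman-6-yl trifluoromethanesulfonate
Product: 6 2,2-dimethylchroman-6-carbaldehyde
Conditions: Pd(OAc)2 (5 mol %), 1,3-bis(diphenylphosphino)propane (5 mol %), CO (1 atm), Et3SiH, Et3N, DMF, 70 °C
Reagents that add atoms: carbon monoxide, [C-]#[O+]
Why: Palladium-catalysed reductive carbonylation (formylation) of an aryl triflate: oxidative addition, CO insertion and hydride transfer from the silane to the acylpalladium should give the aldehyde, the chelating bisphosphine being suited to the electron-rich triflate and the cyclic tertiary ether being inert.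

Step 5
Reactants: 7 1-(5-bromo-2,4-dihydroxyphenyl)ethanone; 8 isoprene (2-methylbuta-1,3-diene)
Product: 9 1-[(2S)-6-hydroxy-2-(prop-1-en-2-yl)-2,3-dihydro-1-benzofuran-5-yl]ethanone
Conditions: Pd2(dba)3·CHCl3 (2.5 mol %), chiral tert-butanesulfinamide-based monophosphine ligand (TY-Phos type, antipode giving 2S), NaOPh, CH2Cl2, 80 °C, sealed tube
Reagents that add atoms: none
Why: Asymmetric Heck/Tsuji–Trost heteroannulation (enantioselective Larock-type annulation of an o-bromophenol with a 1,3-diene): the arylpalladium species adds to the unsubstituted vinyl terminus of isoprene and the ortho phenoxide attacks the internal carbon of the resulting π-allyl complex to close the five-membered ring, the chiral ligand deciding the face of C–O bond formation and hence the (2S) centre, while the chelated hydroxyl para to bromine cannot cyclise.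

Step 6
Reactants: 9 1-[(2S)-6-hydroxy-2-(prop-1-en-2-yl)-2,3-dihydro-1-benzofuran-5-yl]ethanone
Product: 10 1-[(2S)-6-hydroxy-2-(2-hydroxypropan-2-yl)-2,3-dihydro-1-benzofuran-5-yl]ethanone
Conditions: Co(acac)2 (20 mol %), PhSiH3, O2 (1 atm), THF, rt; then aq. Na2S2O3
Reagents that add atoms: dioxygen, O=O
Why: Mukaiyama hydration: hydrogen-atom transfer from a cobalt hydride to the 1,1-disubstituted alkene gives the tertiary radical, which is trapped by O2 and reduced to the Markovnikov tertiary alcohol without touching the C2 stereocentre, the aryl ketone or the chelated phenol.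

Step 7
Reactants: 10 1-[(2S)-6-hydroxy-2-(2-hydroxypropan-2-yl)-2,3-dihydro-1-benzofuran-5-yl]ethanone
Product: 11 (2S)-6-(trimethylsilyloxy)-2-[2-(trimethylsilyloxy)propan-2-yl]-5-[1-(trimethylsilyloxy)ethenyl]-2,3-dihydro-1-benzofuran
Conditions: TMSOTf (3.5 equiv), Et3N (4.5 equiv), CH2Cl2, 0 °C to rt; pentane, filtration, used crude
Reagents that add atoms: trimethylsilyl trifluoromethanesulfonate, C[Si](C)(C)OS(=O)(=O)C(F)(F)F
Why: Soft enolisation with a silyl triflate and an amine gives the only possible enol silane of the methyl ketone and caps the phenol and the tertiary alcohol as trimethylsilyl ethers in the same operation, so that no free O–H enters the aldol step.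

Step 8
Reactants: 11 (2S)-6-(trimethylsilyloxy)-2-[2-(trimethylsilyloxy)propan-2-yl]-5-[1-(trimethylsilyloxy)ethenyl]-2,3-dihydro-1-benzofuran; 6 2,2-dimethylchroman-6-carbaldehyde
Product: 14 (3S)-3-(2,2-dimethylchroman-6-yl)-3-hydroxy-1-[(2S)-6-hydroxy-2-(2-hydroxypropan-2-yl)-2,3-dihydro-1-benzofuran-5-yl]propan-1-one (target CNP0419761.2), via trichlorosilyl aldolate 12 (not isolated), via bis-silyl aldol 13 (not isolated)
Conditions: SiCl4 (1.5 equiv), (S,S)-bisphosphoramide [two (S)-N,N'-dimethyl-1,1'-binaphthyl-2,2'-diamine phosphoramide units joined through N,N'-dimethylpentane-1,5-diamine] (5 mol %), iPr2NEt (10 mol %), CH2Cl2, −78 °C; sat. aq. NaHCO3, 0 °C; then citric acid, MeOH/H2O, 0 °C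
Reagents that add atoms: none
Why: Lewis-base-catalysed, SiCl4-mediated enantioselective Mukaiyama aldol addition: the chiral bisphosphoramide-bound trichlorosilyl cation activates aldehyde 6 and blocks its Re face, so the enol silane should add to the Si face through an open transition state and set the (S)-carbinol under catalyst control (the distant C2 centre having no say), after which mild hydrolysis cleaves the Si–O bonds without dehydrating the benzylic alcohol.

Compound list

1 | 4-(4-hydroxyphenyl)butan-2-one | CC(=O)CCc1ccc(O)cc1 | starting material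
2 | 4-(3-hydroxy-3-methylbutyl)phenol | CC(C)(O)CCc1ccc(O)cc1 | intermediate
3 | 2,2-dimethyl-1-oxaspiro[4.5]deca-6,9-dien-8-one | CC1(C)CCC2(O1)C=CC(=O)C=C2 | intermediate
4 | 2,2-dimethylchroman-6-ol | CC1(C)CCc2cc(O)ccc2O1 | intermediate (not isolated)
5 | 2,2-dimethylchroman-6-yl trifluoromethanesulfonate | CC1(C)CCc2cc(OS(=O)(=O)C(F)(F)F)ccc2O1 | intermediate
6 | 2,2-dimethylchroman-6-carbaldehyde | CC1(C)CCc2cc(C=O)ccc2O1 | intermediate
7 | 1-(5-bromo-2,4-dihydroxyphenyl)ethanone | CC(=O)c1cc(Br)c(O)cc1O | starting material
8 | isoprene (2-methylbuta-1,3-diene) | C=CC(C)=C | starting material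
9 | 1-[(2S)-6-hydroxy-2-(prop-1-en-2-yl)-2,3-dihydro-1-benzofuran-5-yl]ethanone | CC(=O)c1cc2c(cc1O)O[C@H](C(C)=C)C2 | intermediate
10 | 1-[(2S)-6-hydroxy-2-(2-hydroxypropan-2-yl)-2,3-dihydro-1-benzofuran-5-yl]ethanone | CC(=O)c1cc2c(cc1O)O[C@H](C(C)(C)O)C2 | intermediate
11 | (2S)-6-(trimethylsilyloxy)-2-[2-(trimethylsilyloxy)propan-2-yl]-5-[1-(trimethylsilyloxy)ethenyl]-2,3-dihydro-1-benzofuran | C=C(O[Si](C)(C)C)c1cc2c(cc1O[Si](C)(C)C)O[C@H](C(C)(C)O[Si](C)(C)C)C2 | intermediate
12 | (3S)-3-(2,2-dimethylchroman-6-yl)-3-(trichlorosilyloxy)-1-{(2S)-6-(trimethylsilyloxy)-2-[2-(trimethylsilyloxy)propan-2-yl]-2,3-dihydro-1-benzofuran-5-yl}propan-1-one | CC1(C)CCc2cc([C@@H](O[Si](Cl)(Cl)Cl)CC(=O)c3cc4c(cc3O[Si](C)(C)C)O[C@H](C(C)(C)O[Si](C)(C)C)C4)ccc2O1 | intermediate (not isolated)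
13 | (3S)-3-(2,2-dimethylchroman-6-yl)-3-hydroxy-1-{(2S)-6-(trimethylsilyloxy)-2-[2-(trimethylsilyloxy)propan-2-yl]-2,3-dihydro-1-benzofuran-5-yl}propan-1-one | CC1(C)CCc2cc([C@@H](O)CC(=O)c3cc4c(cc3O[Si](C)(C)C)O[C@H](C(C)(C)O[Si](C)(C)C)C4)ccc2O1 | intermediate (not isolated)
14 | (3S)-3-(2,2-dimethylchroman-6-yl)-3-hydroxy-1-[(2S)-6-hydroxy-2-(2-hydroxypropan-2-yl)-2,3-dihydro-1-benzofuran-5-yl]propan-1-one | CC1(C)CCc2cc([C@@H](O)CC(=O)c3cc4c(cc3O)O[C@H](C(C)(C)O)C4)ccc2O1 | target

Total step count: 8 steps.
Longest linear sequence: 5 steps (steps 1, 2, 3, 4 and 8); the second branch (steps 5, 6, 7, 8) has 4.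

Steps most likely to fail

Step 3. The activated dienone may ionise the spiro C–O bond (ring opening to phenolic and quinone-methide-derived material) or shift oxygen instead of carbon, and the electron-rich phenol that forms may be consumed by Friedel–Crafts attack on still-activated dienone. The fallback sets out from 3 and introduces the C6 carbon before the ring expansion, so that no phenol, triflate or carbonylation is involved. CeCl3-assisted 1,2-addition of vinylmagnesium bromide (THF, −78 °C) to the dienone carbonyl should give 8-ethenyl-2,2-dimethyl-1-oxaspiro[4.5]deca-6,9-dien-8-ol F1 (either relative configuration serves). Catalytic camphorsulfonic acid in CH2Cl2 at −20 °C should ionise the doubly allylic tertiary alcohol, and the same 1,2-shift of the oxolane CH2 (a dienol–benzene rearrangement) should expand the ring and aromatise directly to 6-ethenyl-2,2-dimethylchroman F2. Ozonolysis (O3, CH2Cl2/MeOH, −78 °C; Me2S) comes back to the route at 6.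

Step 5. Enantiocontrol or turnover may be lost because the substrate carries a second, chelating o-hydroxyacetyl unit that can bind palladium, and the phenoxide may attack the wrong terminus of the allyl complex. The fallback sets out from 7 and sets the centre by reagent-controlled epoxidation and a stereospecific ring closure. Stille coupling with tributyl(3-methylbut-2-en-1-yl)stannane (Pd(PPh3)4, DMF, 90 °C) should give 1-[2,4-dihydroxy-5-(3-methylbut-2-en-1-yl)phenyl]ethanone F3. Silylation (TBSCl, imidazole, DMF) should give 1-[2,4-bis(tert-butyldimethylsilyloxy)-5-(3-methylbut-2-en-1-yl)phenyl]ethanone F4. Shi epoxidation with the D-fructose-derived ketone and KHSO5 at pH 10.5 should give 1-{2,4-bis(tert-butyldimethylsilyloxy)-5-[((2R)-3,3-dimethyloxiran-2-yl)methyl]phenyl}ethanone F5. TBAF (THF, 0 °C) should remove both silyl groups, and the liberated 4-phenoxide should open the epoxide 5-exo at the secondary carbon with inversion. This comes back to the route at 10, so step 6 is not needed.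

Step 8. Facial selectivity may be poor with the hindered ortho-silyloxy enol silane, and the electron-rich benzylic silyl ether may ionise and dehydrate to the enone. The fallback sets out from 10 and 6, makes that enone on purpose, and sets the carbinol by C–B instead of C–C bond formation. Claisen–Schmidt condensation (KOH, EtOH, rt) should give (2E)-3-(2,2-dimethylchroman-6-yl)-1-[(2S)-6-hydroxy-2-(2-hydroxypropan-2-yl)-2,3-dihydro-1-benzofuran-5-yl]prop-2-en-1-one F6. Copper-catalysed enantioselective conjugate borylation (CuCl, NaOtBu, B2pin2, MeOH, THF, with 1-[2-(diphenylphosphino)ferrocenyl]ethyldicyclohexylphosphine in the antipode that gives the 3S product) should give (3S)-3-(2,2-dimethylchroman-6-yl)-1-[(2S)-6-hydroxy-2-(2-hydroxypropan-2-yl)-2,3-dihydro-1-benzofuran-5-yl]-3-(4,4,5,5-tetramethyl-1,3,2-dioxaborolan-2-yl)propan-1-one F7. Oxidation with NaBO3·4H2O (THF/H2O, rt) proceeds with retention and comes back to the route at 14.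

Further compounds
F1 | step 3 | 8-ethenyl-2,2-dimethyl-1-oxaspiro[4.5]deca-6,9-dien-8-ol | CC1(C)CCC2(O1)C=CC(O)(C=C)C=C2
F2 | step 3 | 6-ethenyl-2,2-dimethylchroman | CC1(C)CCc2cc(C=C)ccc2O1
F3 | step 5 | 1-[2,4-dihydroxy-5-(3-methylbut-2-en-1-yl)phenyl]ethanone | CC(=O)c1cc(CC=C(C)C)c(O)cc1O
F4 | step 5 | 1-[2,4-bis(tert-butyldimethylsilyloxy)-5-(3-methylbut-2-en-1-yl)phenyl]ethanone | CC(=O)c1cc(CC=C(C)C)c(O[Si](C)(C)C(C)(C)C)cc1O[Si](C)(C)C(C)(C)C
F5 | step 5 | 1-{2,4-bis(tert-butyldimethylsilyloxy)-5-[((2R)-3,3-dimethyloxiran-2-yl)methyl]phenyl}ethanone | CC(=O)c1cc(C[C@H]2OC2(C)C)c(O[Si](C)(C)C(C)(C)C)cc1O[Si](C)(C)C(C)(C)C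
F6 | step 8 | (2E)-3-(2,2-dimethylchroman-6-yl)-1-[(2S)-6-hydroxy-2-(2-hydroxypropan-2-yl)-2,3-dihydro-1-benzofuran-5-yl]prop-2-en-1-one | CC1(C)CCc2cc(/C=C/C(=O)c3cc4c(cc3O)O[C@H](C(C)(C)O)C4)ccc2O1
F7 | step 8 | (3S)-3-(2,2-dimethylchroman-6-yl)-1-[(2S)-6-hydroxy-2-(2-hydroxypropan-2-yl)-2,3-dihydro-1-benzofuran-5-yl]-3-(4,4,5,5-tetramethyl-1,3,2-dioxaborolan-2-yl)propan-1-one | CC1(C)CCc2cc([C@@H](B3OC(C)(C)C(C)(C)O3)CC(=O)c3cc4c(cc3O)O[C@H](C(C)(C)O)C4)ccc2O1
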